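## Structural features

Arecatannin A2 is a linear B-type procyanidin tetramer: three (2R,3R)-epicatechin units stacked on a (2R,3S)-catechin terminus. Each unit is a chroman (ring A fused to the pyran ring C) with a catechol ring B on C2 and a hydroxyl on C3. The units are joined by three C4→C8 bonds (all 4β), so each upper ring C carries three contiguous stereocentres C2, C3 and C4 (2,3-cis, 3,4-trans, all R except C4 of the third unit, which is S), eleven in the whole molecule. Every C4 is a diarylmethine wedged between two ortho-oxygenated rings. The twenty free hydroxyls (phloroglucinol and catechol types) oxidise readily and, under base, open ring C and epimerise C2. The interflavan bonds are cleaved by acid because ring A stabilises a cation at C4, so all oxygens stay benzylated until a final neutral hydrogenolysis. The real difficulty is forging the congested C4–C8 bonds with control of C8 against C6 and of the C4 configuration, together with the 2,3-cis relationship, which is not the thermodynamic one. The feature exploited lies in ring C of the third unit (the one bonded to catechin C8): O1 sits between ring A carbon C8a and C2, so ring C without O1 is a 3-aryl-indan-1-one whose C3 is the future C4 and whose carbonyl hangs on the one ring A carbon meta to both ring oxygens. The diarylmethine carbon is (R) in both the ketone and the lactone of the ring expansion, matching the geometry of C4 (S) of the target, so these two structures need no correction.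

## Logic of the disconnections

32 to 31: the twenty O–benzyl bonds and the C8–Br bond of the top unit are cut. One protecting-group type and one blocking atom, both removable by neutral reduction, keep every earlier intermediate lipophilic and non-acidic. The forward step must clear all of them without letting HBr accumulate near the acid-labile interflavan bonds.

31 to 30 and 23: the central C4–C8 bond (second unit C4 to third unit C8) is cut, halving the molecule into two dimers. The cut follows the native polarity, a ring A stabilised C4 cation attacked trans to the axial C3 oxygen. This replaces repeated ring construction on ever larger oligomers, each round of which would need a C8 handle installed beside two competing C6 positions. The forward step needs activation that spares the existing interflavan bonds, attack at the upper C8 of 23, and no self-condensation of 30, whose own C8 is blocked by bromine.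

30 to 28 and 29, then to 27, 26, 25 and 24: the upper C4–C8 bond is cut, then the C4–S, C8–Br and C4–O bonds and the benzyl ethers. Both upper units come from the chiral pool with C2 and C3 in place, and 27 is a common branch point. The forward coupling must ionise only the hard C4 acetal of 28 and leave the soft C4 sulfide of 29 for the later union. The oxidation of 26 must be selective for C4.

23 to 22: O1–C2 of the third unit is cut. Closing ring C by displacement at benzylic C2 with inversion turns an acyclic anti pattern into the disfavoured 2,3-cis ring. The forward step must be a clean bimolecular-type displacement at an electron-rich benzylic carbon.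

22 to 21, then to 17 and 19, then to 16: the C2–H bond, the C2–aryl bond and the amide C–N bond are cut. The lactone carbonyl carbon becomes C2 and ring B arrives as an aryl nucleophile. The amide 17 is interposed because an aryl ester would release the ketone in front of the organometallic and invite double addition. The forward steps must not epimerise C3, which is alpha to the carbonyl, and the reduction must follow the chelate model.

16 to 15 to 13: the C3–O bond (and its benzyl group) is cut. The oxygen is introduced by enolate oxidation, steered trans by the C4 substituent, which leaves a lactone with a single stereocentre. The forward step needs a stable aryl-ester enolate and a non-basic benzylation.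

13 to 11: the O1–C8a bond is cut, contracting the lactone to the five-membered aryl ketone. This puts the carbonyl on the ring carbon meta to both oxygens, where electrophilic substitution cannot place it, and turns the C4–C8 bond and the C4 centre into an enone arylation problem. The forward oxygen insertion must occur on the aryl side, must not oxidise the benzylated rings, and must leave C4 alone.

11 to 10, then to 9 and 6: the C4–C4a bond is cut, then the enone C=C. An ortho-bromide and the enone close the five-membered ring on palladium under a chiral ligand. This replaces an acid cyclisation, dehydrogenation and reduction sequence that would make, destroy and remake the stereocentre and would expose benzyl ethers to hot acid. The forward step needs catalyst control at a hindered beta-carbon and insertion faster than hydrodebromination.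

6 to 4, 3, 2 and 1; 9 to 8 and 7; 19 to 18: the formyl C–C bond, the C–Br bonds and the benzyl ethers are cut, reaching the three simple starting materials. The forward brominations must be regioselective (C8 of the flavan, the position ortho to acetyl in 8).

## Other disconnections considered

Alternative 1: The cut removes ring A of the top unit as a whole, breaking C4–C4a and O1–C2 together. This leaves 3,5-bis(benzyloxy)phenol A2 and the enone A3, in which the lower three units carry the 3-aryl-3-oxopropenyl group on C8. In the forward sense a BINOL-derived chiral phosphoric acid would promote Friedel–Crafts conjugate addition of the ortho carbon of A2 to the beta-carbon of A3, then condensation of the phenol oxygen with the ketone, to give the 4H-chromene A1.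
- In its favour: two ring bonds and the C4 centre form in one catalytic operation with no oxidant near electron-rich arenes. On bond economy and chemoselectivity it is better than the ring expansion, which makes one bond and no stereocentre.
- Against it here: A3 already contains both lower interflavan bonds, so the method serves only the last ring. A2 can also react para to its hydroxyl. Facial control by the acid on a substrate with eight stereocentres and a very large beta-aryl group is unproven.
- Against it further: A1 is an enol ether at the wrong oxidation pattern. Hydroboration would give the 2,3-trans alcohol, so a face-selective oxygenation at C3 and hydride delivery at C2 would still be needed.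
- Comparison: both plans rely on catalyst control at C4 and are equal there. Alternative 1 is shorter per ring, but it is linear at tetramer level and less secure at C2 and C3.

Alternative 2: The cut is C4–C4a of the third unit with O1–C2 already present, in the acyclic aryl ether A5. In the forward sense BF3·OEt2 ionises the C4 methyl ether and the tethered 3,5-bis(benzyloxy)phenyl ether attacks through an ortho carbon to give A4, which is the same compound as 23.
- In its favour: the cation is the native reactivity of flavan C4, the nucleophilic ring is symmetrical so there is no regiochemical question, and no redox adjustment follows. On step economy from the acyclic stage it is the equal or the better of the chosen plan (no oxidation, no amide detour).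
- Against it here: A5 needs an aryl ether at an electron-rich benzylic carbon of defined configuration, the same weakness as the Mitsunobu step of the chosen plan, so the two are equal on that point.
- Against it further: the C4 configuration would be set by 1,2-induction in a flexible forming ring, not by a catalyst on a rigid substrate. The long-lived cation may also be captured by C6 of a second molecule.
- Comparison: structurally more direct; mechanistically less controlled at C4.

Alternative 3: The cut is C2=C3 in the diene A7, which carries a 1-aryl-vinyl ether on the ring A oxygen and a vinyl group on C4. In the forward sense the second-generation Grubbs catalyst RuCl2(=CHPh)(H2IMes)(PCy3) would close ring C to the 4H-chromene A6 with loss of ethylene.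
- In its favour: neutral conditions, C4 set before closure as in the chosen plan, and no peracid near the benzylated rings. On chemoselectivity it is better than the Baeyer–Villiger step.
- Against it here: the C4–H of A7 is allylic and doubly benzylic, so ruthenium hydride-mediated alkene migration could erase the stereocentre. Metathesis onto a 1,1-disubstituted electron-rich enol ether is slow.
- Against it further: A6 needs the same C3 oxygenation and C2 hydride delivery as A1.
- Comparison: step count is similar or slightly lower; stereochemical security at C2 and C3 is lower than with the lactone, where the carbonyl carbon becomes C2 and the enolate gives C3.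

Key step: step 9

Remarks and assumptions.
- Flavan numbering (O1, C2, C3, C4, C4a, C5–C8, C8a) is kept for ring-opened intermediates. "Penta-O-benzylcatechin-8-yl" means the (2R,3S)-3,5,7,3',4'-pentakis(benzyloxy)flavan-8-yl group.
- Organolithiums, the enolate and the peroxide adduct that are generated and consumed in the flask are numbered. Shorter-lived cations and phosphonium species are described in words.
- (−)-Epicatechin and the common reagents are taken as purchased.
- Which antipode of the bisphosphine in step 8 delivers the (R) centre must be found in the first run. The (R)-ligand is written, and its mirror image would be used if the sense is opposite.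

## Route

Step 1
Reactants: 1 (+)-catechin
Product: 2 5,7,3',4'-tetra-O-benzyl-(+)-catechin
Conditions: BnBr, K2CO3, DMF, 0 °C → rt
Reagents that add atoms: benzyl bromide, BrCc1ccccc1
Why: Williamson etherification; K2CO3 deprotonates the four phenols but not the secondary 3-OH, and the mild base at low temperature avoids ring-opening epimerisation at C2.

Step 2
Reactants: 2 5,7,3',4'-tetra-O-benzyl-(+)-catechin
Product: 3 3,5,7,3',4'-penta-O-benzyl-(+)-catechin
Conditions: NaH, BnBr, n-Bu4NI (cat.), DMF, 0 °C → rt
Reagents that add atoms: benzyl bromide, BrCc1ccccc1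
Why: Williamson etherification of the remaining secondary alcohol through its sodium alkoxide; with all phenols capped there is no pathway for C2 epimerisation.

Step 3
Reactants: 3 3,5,7,3',4'-penta-O-benzyl-(+)-catechin
Product: 4 8-bromo-3,5,7,3',4'-penta-O-benzylcatechin
Conditions: NBS, CH2Cl2, −78 °C → rt
Reagents that add atoms: N-bromosuccinimide, O=C1CCC(=O)N1Br
Why: Electrophilic aromatic bromination; ring A is the most electron-rich ring, and C8, flanked by O1 and O7, is the known kinetic site for monobromination of benzylated flavan-3-ols in preference to C6.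

Step 4
Reactants: 4 8-bromo-3,5,7,3',4'-penta-O-benzylcatechin
Product: 6 3,5,7,3',4'-penta-O-benzylcatechin-8-carbaldehyde, via 8-lithio-penta-O-benzylcatechin 5 (not isolated)
Conditions: n-BuLi, THF, −78 °C; DMF, −78 → 0 °C; H2O
Reagents that add atoms: N,N-dimethylformamide, CN(C)C=O
Why: Bromine–lithium exchange followed by formylation; the hemiaminal alkoxide releases the aldehyde only on work-up, and benzyl ethers tolerate the organolithium at −78 °C.

Step 5
Reactants: 7 3',5'-dihydroxyacetophenone
Product: 8 3',5'-bis(benzyloxy)acetophenone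
Conditions: BnBr, K2CO3, acetone, reflux
Reagents that add atoms: benzyl bromide, BrCc1ccccc1
Why: Williamson etherification of two phenols; the methyl ketone is not alkylated by carbonate.

Step 6
Reactants: 8 3',5'-bis(benzyloxy)acetophenone
Product: 9 2'-bromo-3',5'-bis(benzyloxy)acetophenone
Conditions: NBS (1.0 equiv), MeCN, 0 °C → rt
Reagents that add atoms: N-bromosuccinimide, O=C1CCC(=O)N1Br
Why: Electrophilic aromatic bromination; the carbon ortho to acetyl is para to one benzyloxy group and ortho to the other and is less hindered than C4' between the two ethers, and a polar solvent without initiator favours ring over side-chain bromination.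

Step 7
Reactants: 9 2'-bromo-3',5'-bis(benzyloxy)acetophenone; 6 3,5,7,3',4'-penta-O-benzylcatechin-8-carbaldehyde
Product: 10 (E)-1-[2-bromo-3,5-bis(benzyloxy)phenyl]-3-(penta-O-benzylcatechin-8-yl)prop-2-en-1-one
Conditions: KOH, EtOH–THF, rt
Reagents that add atoms: none
Why: Claisen–Schmidt aldol condensation between a methyl ketone and a non-enolisable aldehyde; dehydration gives the (E)-enone and no stereocentre is formed.

Step 8
Reactants: 10 (E)-1-[2-bromo-3,5-bis(benzyloxy)phenyl]-3-(penta-O-benzylcatechin-8-yl)prop-2-en-1-one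
Product: 11 (3R)-4,6-bis(benzyloxy)-3-(penta-O-benzylcatechin-8-yl)indan-1-one
Conditions: Pd(OAc)2 (10 mol%), (R)-3,5-Xyl-MeO-BIPHEP (12 mol%), HCO2Na, DMF, 80 °C
Reagents that add atoms: none
Why: Asymmetric reductive Heck cyclisation: zerovalent palladium inserts into the C–Br bond, 5-endo carbopalladation of the enone forms C4–C4a, the palladium enolate is protonated and formate returns divalent palladium to zerovalent palladium. The (R) centre is set in the migratory insertion by the chiral bisphosphine (catalyst control, the catechin centres being remote). Any minor epimer is a diastereomer and should be removable by chromatography.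

Step 9
Reactants: 11 (3R)-4,6-bis(benzyloxy)-3-(penta-O-benzylcatechin-8-yl)indan-1-one
Product: 13 (4R)-5,7-bis(benzyloxy)-4-(penta-O-benzylcatechin-8-yl)chroman-2-one, via peroxyhemiketal Criegee adduct 12 (not isolated)
Conditions: mCPBA (1.5 equiv), NaHCO3, CH2Cl2, 0 °C → rt
Reagents that add atoms: 3-chloroperbenzoic acid, OOC(=O)c1cccc(Cl)c1
Why: Baeyer–Villiger oxidation: the peracid adds to the indanone carbonyl to give the tetrahedral adduct 12, and ring A carbon C7a migrates from carbon to the proximal peroxide oxygen as 3-chlorobenzoate leaves, the migrating bond lying antiperiplanar to the O–O bond. The closest known reaction type is the peracid ring expansion of 3-aryl-indan-1-ones to 4-aryl-3,4-dihydrocoumarins. Ring C, the six-membered lactone, is not closed by an end-to-end cyclisation but arises by ring expansion of the five-membered ketone through this 1,2-shift, which creates the single new skeletal bond O1–C8a. No stereocentre is formed; C4 is beta to the carbonyl, takes no part in the shift and cannot epimerise by enolisation, so its (R) configuration is carried through. Two selectivities are needed: migration of the aryl and not the methylene carbon, and oxidation of the ketone and not of the electron-rich benzylated rings. The first rests on the higher migratory aptitude of an aryl carbon (pi-participation in the shift) over a primary alkyl carbon, which the two meta-oxygens weaken inductively but should not invert, while the same meta placement denies the carbonyl any resonance donation and keeps it electrophilic. The second rests on the buffer (no strong acid to activate the peracid toward arene hydroxylation), low temperature, a small excess of oxidant and the full etherification of every oxygenated ring. A mild, near-neutral work-up is used because the product is an aryl ester.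

Step 10
Reactants: 13 (4R)-5,7-bis(benzyloxy)-4-(penta-O-benzylcatechin-8-yl)chroman-2-one
Product: 15 (3R,4R)-5,7-bis(benzyloxy)-3-hydroxy-4-(penta-O-benzylcatechin-8-yl)chroman-2-one, via potassium lactone enolate 14 (not isolated)
Conditions: KN(SiMe3)2, THF, −78 °C; 2-(phenylsulfonyl)-3-phenyloxaziridine, −78 °C; AcOH
Reagents that add atoms: 2-(phenylsulfonyl)-3-phenyloxaziridine, O=S(=O)(c1ccccc1)N1OC1c1ccccc1
Why: Enolate hydroxylation with an N-sulfonyloxaziridine; the oxidant approaches the enolate face anti to the pseudoaxial C4 aryl group, which should give the 3,4-trans (3R) alcohol. Keeping the potassium enolate at −78 °C limits ketene formation by phenoxide loss.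

Step 11
Reactants: 15 (3R,4R)-5,7-bis(benzyloxy)-3-hydroxy-4-(penta-O-benzylcatechin-8-yl)chroman-2-one
Product: 16 (3R,4R)-3,5,7-tris(benzyloxy)-4-(penta-O-benzylcatechin-8-yl)chroman-2-one
Conditions: BnBr, Ag2O, 4 Å MS, CH2Cl2, rt, dark
Reagents that add atoms: benzyl bromide, BrCc1ccccc1
Why: Silver oxide-mediated O-benzylation under non-basic conditions, which avoids an alkoxide or enolate that could epimerise C3 or open the aryl ester.

Step 12
Reactants: 16 (3R,4R)-3,5,7-tris(benzyloxy)-4-(penta-O-benzylcatechin-8-yl)chroman-2-one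
Product: 17 (2R,3R)-2-benzyloxy-3-[2,4-bis(benzyloxy)-6-hydroxyphenyl]-N-methoxy-N-methyl-3-(penta-O-benzylcatechin-8-yl)propanamide
Conditions: MeNH(OMe)·HCl, i-PrMgCl, THF, −20 °C
Reagents that add atoms: N,O-dimethylhydroxylamine hydrochloride, CNOC.Cl
Why: Aminolysis of the activated aryl ester by the chloromagnesium amide gives the Weinreb amide and frees the C8a phenol. It is interposed because direct aryllithium addition to the aryl lactone would release the ketone in the flask and lead to double addition.

Step 13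
Reactants: 18 4-bromobenzene-1,2-diol
Product: 19 4-bromo-1,2-bis(benzyloxy)benzene
Conditions: BnBr, K2CO3, DMF, rt
Reagents that add atoms: benzyl bromide, BrCc1ccccc1
Why: Williamson etherification of both catechol oxygens.

Step 14
Reactants: 17 (2R,3R)-2-benzyloxy-3-[2,4-bis(benzyloxy)-6-hydroxyphenyl]-N-methoxy-N-methyl-3-(penta-O-benzylcatechin-8-yl)propanamide; 19 4-bromo-1,2-bis(benzyloxy)benzene
Product: 21 (2R,3R)-2-benzyloxy-1-[3,4-bis(benzyloxy)phenyl]-3-[2,4-bis(benzyloxy)-6-hydroxyphenyl]-3-(penta-O-benzylcatechin-8-yl)propan-1-one, via 3,4-bis(benzyloxy)phenyllithium 20 (not isolated)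
Conditions: 19 (2.6 equiv), n-BuLi (2.5 equiv), THF, −78 °C; then 17, −78 → −30 °C; H2O
Reagents that add atoms: none
Why: Bromine–lithium exchange, then acyl substitution on the Weinreb amide: the first equivalent removes the phenol proton and the second forms a chelated tetrahedral adduct that survives until the quench, so the ketone appears only on work-up. The low temperature protects the C3 centre alpha to the carbonyl.

Step 15
Reactants: 21 (2R,3R)-2-benzyloxy-1-[3,4-bis(benzyloxy)phenyl]-3-[2,4-bis(benzyloxy)-6-hydroxyphenyl]-3-(penta-O-benzylcatechin-8-yl)propan-1-one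
Product: 22 (1S,2R,3R)-2-benzyloxy-1-[3,4-bis(benzyloxy)phenyl]-3-[2,4-bis(benzyloxy)-6-hydroxyphenyl]-3-(penta-O-benzylcatechin-8-yl)propan-1-ol
Conditions: Zn(BH4)2, Et2O–CH2Cl2, −30 → 0 °C
Reagents that add atoms: none
Why: Chelation-controlled ketone reduction (Cram chelate model): zinc bridges the carbonyl and the alpha-benzyloxy oxygen, and hydride arrives anti to the bulky diarylmethyl group, which should give the anti (1S) alcohol.

Step 16
Reactants: 22 (1S,2R,3R)-2-benzyloxy-1-[3,4-bis(benzyloxy)phenyl]-3-[2,4-bis(benzyloxy)-6-hydroxyphenyl]-3-(penta-O-benzylcatechin-8-yl)propan-1-ol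
Product: 23 deca-O-benzyl-epicatechin-(4β→8)-catechin (upper unit 2R,3R,4R; lower unit 2R,3S)
Conditions: PPh3, DIAD, THF, 0 °C → rt
Reagents that add atoms: none
Why: Intramolecular Mitsunobu etherification (6-exo-tet): the C8a phenol displaces the benzylic oxyphosphonium with inversion, turning the anti pattern into the 2,3-cis (2R) ring C. Fast intramolecular capture is relied on to outrun ionisation.

Step 17
Reactants: 24 (−)-epicatechin
Product: 25 5,7,3',4'-tetra-O-benzyl-(−)-epicatechin
Conditions: BnBr, K2CO3, DMF, 0 °C → rt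
Reagents that add atoms: benzyl bromide, BrCc1ccccc1
Why: Williamson etherification of the four phenols, as in step 1.

Step 18
Reactants: 25 5,7,3',4'-tetra-O-benzyl-(−)-epicatechin
Product: 26 3,5,7,3',4'-penta-O-benzyl-(−)-epicatechin
Conditions: NaH, BnBr, n-Bu4NI (cat.), DMF, 0 °C → rt
Reagents that add atoms: benzyl bromide, BrCc1ccccc1
Why: Williamson etherification of the axial 3-OH, as in step 2.

Step 19
Reactants: 26 3,5,7,3',4'-penta-O-benzyl-(−)-epicatechin
Product: 27 4β-(2-ethoxyethoxy)-3,5,7,3',4'-penta-O-benzylepicatechin (3,4-trans)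
Conditions: DDQ, EtOCH2CH2OH, CH2Cl2, rt
Reagents that add atoms: 2-ethoxyethanol, CCOCCO
Why: DDQ benzylic oxidation: hydride abstraction from C4, activated by the ortho and para oxygens of ring A, gives a quinone methide-type cation. The alcohol traps it on the face anti to the axial 3-benzyloxy group (4β).

Step 20
Reactants: 27 4β-(2-ethoxyethoxy)-3,5,7,3',4'-penta-O-benzylepicatechin
Product: 28 8-bromo-4β-(2-ethoxyethoxy)-3,5,7,3',4'-penta-O-benzylepicatechin
Conditions: NBS, CH2Cl2, −40 °C
Reagents that add atoms: N-bromosuccinimide, O=C1CCC(=O)N1Br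
Why: Electrophilic aromatic bromination at C8, as in step 3; the neutral, cold conditions leave the C4 acetal intact.

Step 21
Reactants: 27 4β-(2-ethoxyethoxy)-3,5,7,3',4'-penta-O-benzylepicatechin
Product: 29 4β-(2,6-dimethylphenylthio)-3,5,7,3',4'-penta-O-benzylepicatechin (3,4-trans)
Conditions: 2,6-Me2C6H3SH, BF3·OEt2, CH2Cl2, −78 °C
Reagents that add atoms: 2,6-dimethylbenzenethiol, Cc1cccc(C)c1S
Why: Lewis acid-mediated exchange of the C4 acetal for a thioether through the C4 cation; the thiol adds anti to the axial 3-benzyloxy group (4β).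

Step 22
Reactants: 28 8-bromo-4β-(2-ethoxyethoxy)-3,5,7,3',4'-penta-O-benzylepicatechin; 29 4β-(2,6-dimethylphenylthio)-3,5,7,3',4'-penta-O-benzylepicatechin
Product: 30 [8-bromo-penta-O-benzylepicatechin]-(4β→8)-[4β-(2,6-dimethylphenylthio)-penta-O-benzylepicatechin]
Conditions: BF3·OEt2, CH2Cl2, −78 °C
Reagents that add atoms: none
Why: Friedel–Crafts-type C4→C8 coupling: the hard Lewis acid ionises only the C4–O group of 28, and C8 of 29 attacks the cation anti to the axial 3-benzyloxy group (4β). Bromine on C8 of 28 prevents self-condensation, and the soft C4–S bond of 29 should be inert to BF3 at this temperature.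

Step 23
Reactants: 30 [8-bromo-penta-O-benzylepicatechin]-(4β→8)-[4β-(2,6-dimethylphenylthio)-penta-O-benzylepicatechin]; 23 deca-O-benzyl-epicatechin-(4β→8)-catechin
Product: 31 8-bromo-eicosa-O-benzyl-arecatannin A2 (bromine on C8 of the top unit)
Conditions: I2, Ag2O, 4 Å MS, CH2Cl2, −78 → −30 °C
Reagents that add atoms: none
Why: Thiophilic activation followed by Friedel–Crafts-type coupling: the iodonium species from I2 and Ag2O turns the C4 sulfide of 30 into a leaving group. The C4 cation is captured by C8 of the upper unit of 23 (flanked by O1 and O7, the most nucleophilic free position) anti to the 3-benzyloxy group, forming the third 4β→8 bond.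

Step 24
Reactants: 31 8-bromo-eicosa-O-benzyl-arecatannin A2
Product: 32 arecatannin A2
Conditions: H2 (1 atm), Pd(OH)2/C, Et3N, THF–MeOH–H2O, rt
Reagents that add atoms: none
Why: Heterogeneous catalytic hydrogenolysis of twenty benzyl ethers and the aryl C–Br bond; Et3N traps HBr so the acid-labile interflavan bonds survive, and no stereocentre is touched.

## Compound list

1 | (+)-catechin, (2R,3S) | Oc1cc(O)c2c(c1)O[C@H](c1ccc(O)c(O)c1)[C@@H](O)C2 | starting material
2 | 5,7,3',4'-tetra-O-benzyl-(+)-catechin | c3ccccc3COc1cc(OCc3ccccc3)c2c(c1)O[C@H](c1ccc(OCc3ccccc3)c(OCc3ccccc3)c1)[C@@H](O)C2 | intermediate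
3 | 3,5,7,3',4'-penta-O-benzyl-(+)-catechin | c3ccccc3COc1cc(OCc3ccccc3)c2c(c1)O[C@H](c1ccc(OCc3ccccc3)c(OCc3ccccc3)c1)[C@@H](OCc3ccccc3)C2 | intermediate
4 | 8-bromo-3,5,7,3',4'-penta-O-benzylcatechin | Brc1c(OCc3ccccc3)cc(OCc3ccccc3)c2c1O[C@H](c1ccc(OCc3ccccc3)c(OCc3ccccc3)c1)[C@@H](OCc3ccccc3)C2 | intermediate
5 | 8-lithio-3,5,7,3',4'-penta-O-benzylcatechin (not isolated) | [Li]c1c(OCc3ccccc3)cc(OCc3ccccc3)c2c1O[C@H](c1ccc(OCc3ccccc3)c(OCc3ccccc3)c1)[C@@H](OCc3ccccc3)C2 | intermediate
6 | 3,5,7,3',4'-penta-O-benzylcatechin-8-carbaldehyde | O=Cc1c(OCc3ccccc3)cc(OCc3ccccc3)c2c1O[C@H](c1ccc(OCc3ccccc3)c(OCc3ccccc3)c1)[C@@H](OCc3ccccc3)C2 | intermediate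
7 | 3',5'-dihydroxyacetophenone | CC(=O)c1cc(O)cc(O)c1 | starting material
8 | 3',5'-bis(benzyloxy)acetophenone | CC(=O)c1cc(OCc2ccccc2)cc(OCc2ccccc2)c1 | intermediate
9 | 2'-bromo-3',5'-bis(benzyloxy)acetophenone | CC(=O)c1cc(OCc2ccccc2)cc(OCc2ccccc2)c1Br | intermediate
10 | (E)-1-[2-bromo-3,5-bis(benzyloxy)phenyl]-3-(penta-O-benzylcatechin-8-yl)prop-2-en-1-one | O=C(/C=C/c1c(OCc3ccccc3)cc(OCc3ccccc3)c2c1O[C@H](c1ccc(OCc3ccccc3)c(OCc3ccccc3)c1)[C@@H](OCc3ccccc3)C2)c1cc(OCc3ccccc3)cc(OCc3ccccc3)c1Br | intermediate
11 | (3R)-4,6-bis(benzyloxy)-3-(penta-O-benzylcatechin-8-yl)indan-1-one | O=C5C[C@@H](c1c(OCc3ccccc3)cc(OCc3ccccc3)c2c1O[C@H](c1ccc(OCc3ccccc3)c(OCc3ccccc3)c1)[C@@H](OCc3ccccc3)C2)c6c5cc(OCc3ccccc3)cc6OCc3ccccc3 | intermediate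
12 | peroxyhemiketal (Criegee adduct) of 11 and 3-chloroperbenzoic acid, C1 configuration undefined (not isolated) | OC5(OOC(=O)c7cccc(Cl)c7)C[C@@H](c1c(OCc3ccccc3)cc(OCc3ccccc3)c2c1O[C@H](c1ccc(OCc3ccccc3)c(OCc3ccccc3)c1)[C@@H](OCc3ccccc3)C2)c6c5cc(OCc3ccccc3)cc6OCc3ccccc3 | intermediate
13 | (4R)-5,7-bis(benzyloxy)-4-(penta-O-benzylcatechin-8-yl)chroman-2-one | c3ccccc3COc1cc(OCc3ccccc3)c2c(c1)OC(=O)C[C@H]2c1c(OCc3ccccc3)cc(OCc3ccccc3)c2c1O[C@H](c1ccc(OCc3ccccc3)c(OCc3ccccc3)c1)[C@@H](OCc3ccccc3)C2 | intermediate
14 | potassium enolate of 13 (not isolated) | c3ccccc3COc1cc(OCc3ccccc3)c2c(c1)OC([O-])=C[C@H]2c1c(OCc3ccccc3)cc(OCc3ccccc3)c2c1O[C@H](c1ccc(OCc3ccccc3)c(OCc3ccccc3)c1)[C@@H](OCc3ccccc3)C2.[K+] | intermediate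
15 | (3R,4R)-5,7-bis(benzyloxy)-3-hydroxy-4-(penta-O-benzylcatechin-8-yl)chroman-2-one (3,4-trans) | c3ccccc3COc1cc(OCc3ccccc3)c2c(c1)OC(=O)[C@H](O)[C@H]2c1c(OCc3ccccc3)cc(OCc3ccccc3)c2c1O[C@H](c1ccc(OCc3ccccc3)c(OCc3ccccc3)c1)[C@@H](OCc3ccccc3)C2 | intermediate
16 | (3R,4R)-3,5,7-tris(benzyloxy)-4-(penta-O-benzylcatechin-8-yl)chroman-2-one | c3ccccc3COc1cc(OCc3ccccc3)c2c(c1)OC(=O)[C@H](OCc3ccccc3)[C@H]2c1c(OCc3ccccc3)cc(OCc3ccccc3)c2c1O[C@H](c1ccc(OCc3ccccc3)c(OCc3ccccc3)c1)[C@@H](OCc3ccccc3)C2 | intermediate
17 | (2R,3R)-2-benzyloxy-3-[2,4-bis(benzyloxy)-6-hydroxyphenyl]-N-methoxy-N-methyl-3-(penta-O-benzylcatechin-8-yl)propanamide | CON(C)C(=O)[C@H](OCc3ccccc3)[C@H](c1c(OCc3ccccc3)cc(OCc3ccccc3)cc1O)c1c(OCc3ccccc3)cc(OCc3ccccc3)c2c1O[C@H](c1ccc(OCc3ccccc3)c(OCc3ccccc3)c1)[C@@H](OCc3ccccc3)C2 | intermediate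
18 | 4-bromobenzene-1,2-diol | Oc1ccc(Br)cc1O | starting material
19 | 4-bromo-1,2-bis(benzyloxy)benzene | Brc1ccc(OCc2ccccc2)c(OCc2ccccc2)c1 | intermediate
20 | 3,4-bis(benzyloxy)phenyllithium (not isolated) | [Li]c1ccc(OCc2ccccc2)c(OCc2ccccc2)c1 | intermediate
21 | (2R,3R)-2-benzyloxy-1-[3,4-bis(benzyloxy)phenyl]-3-[2,4-bis(benzyloxy)-6-hydroxyphenyl]-3-(penta-O-benzylcatechin-8-yl)propan-1-one | O=C(c1ccc(OCc3ccccc3)c(OCc3ccccc3)c1)[C@H](OCc3ccccc3)[C@H](c1c(OCc3ccccc3)cc(OCc3ccccc3)cc1O)c1c(OCc3ccccc3)cc(OCc3ccccc3)c2c1O[C@H](c1ccc(OCc3ccccc3)c(OCc3ccccc3)c1)[C@@H](OCc3ccccc3)C2 | intermediate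
22 | (1S,2R,3R)-2-benzyloxy-1-[3,4-bis(benzyloxy)phenyl]-3-[2,4-bis(benzyloxy)-6-hydroxyphenyl]-3-(penta-O-benzylcatechin-8-yl)propan-1-ol | O[C@@H](c1ccc(OCc3ccccc3)c(OCc3ccccc3)c1)[C@H](OCc3ccccc3)[C@H](c1c(OCc3ccccc3)cc(OCc3ccccc3)cc1O)c1c(OCc3ccccc3)cc(OCc3ccccc3)c2c1O[C@H](c1ccc(OCc3ccccc3)c(OCc3ccccc3)c1)[C@@H](OCc3ccccc3)C2 | intermediate
23 | deca-O-benzyl-epicatechin-(4β→8)-catechin | c3ccccc3COc1cc(OCc3ccccc3)c2c(c1)O[C@H](c1ccc(OCc3ccccc3)c(OCc3ccccc3)c1)[C@H](OCc3ccccc3)[C@H]2c1c(OCc3ccccc3)cc(OCc3ccccc3)c2c1O[C@H](c1ccc(OCc3ccccc3)c(OCc3ccccc3)c1)[C@@H](OCc3ccccc3)C2 | intermediate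
24 | (−)-epicatechin, (2R,3R) | Oc1cc(O)c2c(c1)O[C@H](c1ccc(O)c(O)c1)[C@H](O)C2 | starting material
25 | 5,7,3',4'-tetra-O-benzyl-(−)-epicatechin | c3ccccc3COc1cc(OCc3ccccc3)c2c(c1)O[C@H](c1ccc(OCc3ccccc3)c(OCc3ccccc3)c1)[C@H](O)C2 | intermediate
26 | 3,5,7,3',4'-penta-O-benzyl-(−)-epicatechin | c3ccccc3COc1cc(OCc3ccccc3)c2c(c1)O[C@H](c1ccc(OCc3ccccc3)c(OCc3ccccc3)c1)[C@H](OCc3ccccc3)C2 | intermediate
27 | 4β-(2-ethoxyethoxy)-3,5,7,3',4'-penta-O-benzylepicatechin | c3ccccc3COc1cc(OCc3ccccc3)c2c(c1)O[C@H](c1ccc(OCc3ccccc3)c(OCc3ccccc3)c1)[C@H](OCc3ccccc3)[C@H]2OCCOCC | intermediate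
28 | 8-bromo-4β-(2-ethoxyethoxy)-3,5,7,3',4'-penta-O-benzylepicatechin | c3ccccc3COc1cc(OCc3ccccc3)c2c(c1Br)O[C@H](c1ccc(OCc3ccccc3)c(OCc3ccccc3)c1)[C@H](OCc3ccccc3)[C@H]2OCCOCC | intermediate
29 | 4β-(2,6-dimethylphenylthio)-3,5,7,3',4'-penta-O-benzylepicatechin | c3ccccc3COc1cc(OCc3ccccc3)c2c(c1)O[C@H](c1ccc(OCc3ccccc3)c(OCc3ccccc3)c1)[C@H](OCc3ccccc3)[C@H]2Sc1c(C)cccc1C | intermediate
30 | [8-bromo-penta-O-benzylepicatechin]-(4β→8)-[4β-(2,6-dimethylphenylthio)-penta-O-benzylepicatechin] | c3ccccc3COc1cc(OCc3ccccc3)c2c(c1Br)O[C@H](c1ccc(OCc3ccccc3)c(OCc3ccccc3)c1)[C@H](OCc3ccccc3)[C@H]2c1c(OCc3ccccc3)cc(OCc3ccccc3)c2c1O[C@H](c1ccc(OCc3ccccc3)c(OCc3ccccc3)c1)[C@H](OCc3ccccc3)[C@H]2Sc1c(C)cccc1C | intermediate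
31 | 8-bromo-eicosa-O-benzyl-arecatannin A2 (bromine on C8 of the top unit) | c3ccccc3COc1cc(OCc3ccccc3)c2c(c1Br)O[C@H](c1ccc(OCc3ccccc3)c(OCc3ccccc3)c1)[C@H](OCc3ccccc3)[C@H]2c1c(OCc3ccccc3)cc(OCc3ccccc3)c2c1O[C@H](c1ccc(OCc3ccccc3)c(OCc3ccccc3)c1)[C@H](OCc3ccccc3)[C@H]2c1c(OCc3ccccc3)cc(OCc3ccccc3)c2c1O[C@H](c1ccc(OCc3ccccc3)c(OCc3ccccc3)c1)[C@H](OCc3ccccc3)[C@H]2c1c(OCc3ccccc3)cc(OCc3ccccc3)c2c1O[C@H](c1ccc(OCc3ccccc3)c(OCc3ccccc3)c1)[C@@H](OCc3ccccc3)C2 | intermediate
32 | arecatannin A2, epicatechin-(4β→8)-epicatechin-(4β→8)-epicatechin-(4β→8)-catechin | Oc1cc(O)c2c(c1)O[C@H](c1ccc(O)c(O)c1)[C@H](O)[C@H]2c1c(O)cc(O)c2c1O[C@H](c1ccc(O)c(O)c1)[C@H](O)[C@H]2c1c(O)cc(O)c2c1O[C@H](c1ccc(O)c(O)c1)[C@H](O)[C@H]2c1c(O)cc(O)c2c1O[C@H](c1ccc(O)c(O)c1)[C@@H](O)C2 | target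

## Step count and least certain steps

Total: 24 steps. Longest linear sequence: 15 steps (1–4, 7–12, 14–16, 23, 24).

Step 9 (key step). Most likely to go wrong: electrophilic hydroxylation of the benzylated phloroglucinol ring of the catechin unit (its C6 is free) by the peracid, which can compete because addition to a hindered aryl ketone is slow. Partial methylene migration is also possible, because the migrating aryl carbon is inductively deactivated by two meta-oxygens. Within the same approach the peracid could be exchanged for Me3SiOOSiMe3 with SnCl4, a peroxide that is not an electrophilic oxygen donor toward arenes. The fallback avoids oxygen insertion altogether and sets out from 6: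
- Knoevenagel–Doebner condensation with malonic acid (pyridine, piperidine, 80 °C) should give (E)-3-(penta-O-benzylcatechin-8-yl)acrylic acid F1.
- Acid-mediated hydroarylation and lactonisation of F1 with 3,5-bis(benzyloxy)phenol F2 (CF3CO2H, CH2Cl2, 0 °C → rt) should give the dihydrocoumarin directly, as 13 together with its C4 epimer, (4S)-5,7-bis(benzyloxy)-4-(penta-O-benzylcatechin-8-yl)chroman-2-one F3.
- The two are diastereomers and would be separated by chromatography. The route is rejoined at 13, at the price of catalyst control over C4.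

Step 8. Most likely to go wrong: reduction of the arylpalladium bromide by formate before the slow insertion into a beta-carbon that carries a di-ortho-substituted aryl group (hydrodebromination), simple conjugate reduction of the enone, or poor facial discrimination. The fallback replaces carbopalladation by boron-to-rhodium transmetalation and sets out from 9:
- Miyaura borylation (B2pin2, Pd(dppf)Cl2, KOAc, dioxane, 80 °C) should give 1-[3,5-bis(benzyloxy)-2-(4,4,5,5-tetramethyl-1,3,2-dioxaborolan-2-yl)phenyl]ethanone F4.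
- Claisen–Schmidt condensation of F4 with 6 should give the boryl chalcone (E)-1-[3,5-bis(benzyloxy)-2-(4,4,5,5-tetramethyl-1,3,2-dioxaborolan-2-yl)phenyl]-3-(penta-O-benzylcatechin-8-yl)prop-2-en-1-one F5.
- Asymmetric intramolecular 1,4-addition catalysed by monovalent rhodium ([RhCl(C2H4)2]2, chiral phosphoramidite, aqueous K3PO4, toluene) needs no hydride donor and rejoins the route at 11.

Step 16. Most likely to go wrong: ionisation of the activated oxyphosphonium to a 4-alkoxybenzyl cation, leading to loss of stereospecificity at C2 (closure with partial retention) or to elimination.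

Step 23. Most likely to go wrong: slow union of two hindered dimers, which would let iodination of the free ring positions of the nucleophile by the promoter, or attack through a C6 position, compete with the desired capture at C8. The fallback adds the top two units one at a time with the hard Lewis acid only and sets out from 23 and 28:
- Coupling with BF3·OEt2 in CH2Cl2 at −78 °C should give the capped trimer [8-bromo-penta-O-benzylepicatechin]-(4β→8)-[penta-O-benzylepicatechin]-(4β→8)-[penta-O-benzylcatechin] F6.
- Bromine–lithium exchange (n-BuLi, THF, −78 °C) and a methanol quench should give the trimer [penta-O-benzylepicatechin]-(4β→8)-[penta-O-benzylepicatechin]-(4β→8)-[penta-O-benzylcatechin] F7.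
- A second BF3·OEt2 coupling of F7 with 28 rejoins the route at 31.

## Further compounds

F1 | step 9 | (E)-3-(penta-O-benzylcatechin-8-yl)acrylic acid | OC(=O)/C=C/c1c(OCc3ccccc3)cc(OCc3ccccc3)c2c1O[C@H](c1ccc(OCc3ccccc3)c(OCc3ccccc3)c1)[C@@H](OCc3ccccc3)C2
F2 | step 9 | 3,5-bis(benzyloxy)phenol | Oc1cc(OCc2ccccc2)cc(OCc2ccccc2)c1
F3 | step 9 | (4S)-5,7-bis(benzyloxy)-4-(penta-O-benzylcatechin-8-yl)chroman-2-one (C4 epimer of 13) | c3ccccc3COc1cc(OCc3ccccc3)c2c(c1)OC(=O)C[C@@H]2c1c(OCc3ccccc3)cc(OCc3ccccc3)c2c1O[C@H](c1ccc(OCc3ccccc3)c(OCc3ccccc3)c1)[C@@H](OCc3ccccc3)C2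
F4 | step 8 | 1-[3,5-bis(benzyloxy)-2-(4,4,5,5-tetramethyl-1,3,2-dioxaborolan-2-yl)phenyl]ethanone | CC(=O)c1cc(OCc2ccccc2)cc(OCc2ccccc2)c1B4OC(C)(C)C(C)(C)O4
F5 | step 8 | (E)-1-[3,5-bis(benzyloxy)-2-(4,4,5,5-tetramethyl-1,3,2-dioxaborolan-2-yl)phenyl]-3-(penta-O-benzylcatechin-8-yl)prop-2-en-1-one | O=C(/C=C/c1c(OCc3ccccc3)cc(OCc3ccccc3)c2c1O[C@H](c1ccc(OCc3ccccc3)c(OCc3ccccc3)c1)[C@@H](OCc3ccccc3)C2)c1cc(OCc3ccccc3)cc(OCc3ccccc3)c1B4OC(C)(C)C(C)(C)O4
F6 | step 23 | [8-bromo-penta-O-benzylepicatechin]-(4β→8)-[penta-O-benzylepicatechin]-(4β→8)-[penta-O-benzylcatechin] | c3ccccc3COc1cc(OCc3ccccc3)c2c(c1Br)O[C@H](c1ccc(OCc3ccccc3)c(OCc3ccccc3)c1)[C@H](OCc3ccccc3)[C@H]2c1c(OCc3ccccc3)cc(OCc3ccccc3)c2c1O[C@H](c1ccc(OCc3ccccc3)c(OCc3ccccc3)c1)[C@H](OCc3ccccc3)[C@H]2c1c(OCc3ccccc3)cc(OCc3ccccc3)c2c1O[C@H](c1ccc(OCc3ccccc3)c(OCc3ccccc3)c1)[C@@H](OCc3ccccc3)C2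
F7 | step 23 | [penta-O-benzylepicatechin]-(4β→8)-[penta-O-benzylepicatechin]-(4β→8)-[penta-O-benzylcatechin] | c3ccccc3COc1cc(OCc3ccccc3)c2c(c1)O[C@H](c1ccc(OCc3ccccc3)c(OCc3ccccc3)c1)[C@H](OCc3ccccc3)[C@H]2c1c(OCc3ccccc3)cc(OCc3ccccc3)c2c1O[C@H](c1ccc(OCc3ccccc3)c(OCc3ccccc3)c1)[C@H](OCc3ccccc3)[C@H]2c1c(OCc3ccccc3)cc(OCc3ccccc3)c2c1O[C@H](c1ccc(OCc3ccccc3)c(OCc3ccccc3)c1)[C@@H](OCc3ccccc3)C2
A1 | alternative 1 | 5,7-bis(benzyloxy)-2-[3,4-bis(benzyloxy)phenyl]-4-(benzylated trimer-8-yl)-4H-chromene | c3ccccc3COc1cc(OCc3ccccc3)c2c(c1)OC(c1ccc(OCc3ccccc3)c(OCc3ccccc3)c1)=C[C@H]2c1c(OCc3ccccc3)cc(OCc3ccccc3)c2c1O[C@H](c1ccc(OCc3ccccc3)c(OCc3ccccc3)c1)[C@H](OCc3ccccc3)[C@H]2c1c(OCc3ccccc3)cc(OCc3ccccc3)c2c1O[C@H](c1ccc(OCc3ccccc3)c(OCc3ccccc3)c1)[C@H](OCc3ccccc3)[C@H]2c1c(OCc3ccccc3)cc(OCc3ccccc3)c2c1O[C@H](c1ccc(OCc3ccccc3)c(OCc3ccccc3)c1)[C@@H](OCc3ccccc3)C2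
A2 | alternative 1 | 3,5-bis(benzyloxy)phenol | Oc1cc(OCc2ccccc2)cc(OCc2ccccc2)c1
A3 | alternative 1 | (E)-1-[3,4-bis(benzyloxy)phenyl]-3-(benzylated epicatechin-(4β→8)-epicatechin-(4β→8)-catechin-8-yl)prop-2-en-1-one | O=C(/C=C/c1c(OCc3ccccc3)cc(OCc3ccccc3)c2c1O[C@H](c1ccc(OCc3ccccc3)c(OCc3ccccc3)c1)[C@H](OCc3ccccc3)[C@H]2c1c(OCc3ccccc3)cc(OCc3ccccc3)c2c1O[C@H](c1ccc(OCc3ccccc3)c(OCc3ccccc3)c1)[C@H](OCc3ccccc3)[C@H]2c1c(OCc3ccccc3)cc(OCc3ccccc3)c2c1O[C@H](c1ccc(OCc3ccccc3)c(OCc3ccccc3)c1)[C@@H](OCc3ccccc3)C2)c1ccc(OCc3ccccc3)c(OCc3ccccc3)c1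
A4 | alternative 2 | deca-O-benzyl-epicatechin-(4β→8)-catechin (identical with 23) | c3ccccc3COc1cc(OCc3ccccc3)c2c(c1)O[C@H](c1ccc(OCc3ccccc3)c(OCc3ccccc3)c1)[C@H](OCc3ccccc3)[C@H]2c1c(OCc3ccccc3)cc(OCc3ccccc3)c2c1O[C@H](c1ccc(OCc3ccccc3)c(OCc3ccccc3)c1)[C@@H](OCc3ccccc3)C2
A5 | alternative 2 | (1R,2R)-2-benzyloxy-1-[3,4-bis(benzyloxy)phenyl]-1-[3,5-bis(benzyloxy)phenoxy]-3-methoxy-3-(penta-O-benzylcatechin-8-yl)propane, C3 configuration undefined | c3ccccc3COc1cc(OCc3ccccc3)cc(c1)O[C@H](c1ccc(OCc3ccccc3)c(OCc3ccccc3)c1)[C@H](OCc3ccccc3)C(OC)c1c(OCc3ccccc3)cc(OCc3ccccc3)c2c1O[C@H](c1ccc(OCc3ccccc3)c(OCc3ccccc3)c1)[C@@H](OCc3ccccc3)C2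
A6 | alternative 3 | 5,7-bis(benzyloxy)-2-[3,4-bis(benzyloxy)phenyl]-4-(penta-O-benzylcatechin-8-yl)-4H-chromene | c3ccccc3COc1cc(OCc3ccccc3)c2c(c1)OC(c1ccc(OCc3ccccc3)c(OCc3ccccc3)c1)=C[C@H]2c1c(OCc3ccccc3)cc(OCc3ccccc3)c2c1O[C@H](c1ccc(OCc3ccccc3)c(OCc3ccccc3)c1)[C@@H](OCc3ccccc3)C2
A7 | alternative 3 | 8-{1-[2,4-bis(benzyloxy)-6-({1-[3,4-bis(benzyloxy)phenyl]vinyl}oxy)phenyl]prop-2-en-1-yl}-penta-O-benzylcatechin, diene with the C4 configuration of A6 | C=C[C@H](c1c(OCc3ccccc3)cc(OCc3ccccc3)cc1OC(=C)c1ccc(OCc3ccccc3)c(OCc3ccccc3)c1)c1c(OCc3ccccc3)cc(OCc3ccccc3)c2c1O[C@H](c1ccc(OCc3ccccc3)c(OCc3ccccc3)c1)[C@@H](OCc3ccccc3)C2
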